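**Retrosynthetic overview**
- The tetronic acid ring is closed last, by Dieckmann condensation of a methyl 2-(propanoyloxy) ester. Its C5 centre is bought as methyl (R)-glycidate (L-serine pool) and the epoxide is opened at CH2 by an (E)-alkenyl metal.
- The (E)-alkenyl metal comes from a C-methyl alkyne (syn-hydrozirconation, iodination). The alkyne is attached at the start by SN2 of propynyllithium on (R)-citronellyl bromide, which supplies the chain CH(CH3) centre.
- Key step: a Johnson–Claisen [3,3]-sigmatropic rearrangement of a divinyl carbinol forms the C–C bond of the furan tether and sets the (E)-trisubstituted alkene of the (E,E)-diene. The carbinol comes from the enal made by ozonolysis and dehydrogenation of the prenyl end.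
- The furan is bought as 3-bromofuran and joined by sp3–sp2 Negishi coupling after the rearrangement.
- Ring order: furan ring bought; tetronic acid ring formed in the final step.

Assumption: the SMILES is read as (5R) at the lactone carbon, (S) at the chain methine and E at all three chain double bonds, in the 4-hydroxy enol form drawn; all reagents named are taken as commercial.

**Step 1**
Reactants: 1 (R)-citronellyl bromide [(6R)-8-bromo-2,6-dimethyloct-2-ene]
Product: 2 (6R)-2,6-dimethylundec-2-en-9-yne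
Conditions: CH3C≡CLi (1.5 equiv), THF/DMPU 4:1, 0 °C → rt
Reagents that add atoms: 1-propynyllithium, [Li]C#CC
Why: SN2 alkylation of the lithium acetylide by the unhindered primary bromide adds the three carbons that later become the (E)-trisubstituted alkene and leaves the bought stereocentre untouched.

**Step 2**
Reactants: 2 (6R)-2,6-dimethylundec-2-en-9-yne
Product: 4 (4S)-4-methylnon-7-ynal, via ozonide 3 (not isolated)
Conditions: O3, CH2Cl2, −78 °C (Sudan red 7B end point); then PPh3, −78 °C → rt
Reagents that add atoms: ozone, [O-][O+]=O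
Why: Ozonolysis cleaves the electron-rich trisubstituted alkene far faster than the internal alkyne, and reductive work-up of the ozonide gives the aldehyde.

**Step 3**
Reactants: 4 (4S)-4-methylnon-7-ynal
Product: 5 (2E,4S)-4-methylnon-2-en-7-ynal
Conditions: IBX (1.3 equiv), DMSO/PhF 1:2, 65 °C
Reagents that add atoms: none
Why: IBX α,β-dehydrogenation of the aldehyde (Nicolaou) gives the conjugated (E)-enal as the thermodynamic isomer, and the now γ-positioned methyl centre is not enolised under these non-basic conditions.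

**Step 4**
Reactants: 5 (2E,4S)-4-methylnon-2-en-7-ynal
Product: 6 (4E,6S)-2,6-dimethylundeca-1,4-dien-9-yn-3-ol (both C3 epimers)
Conditions: CH2=C(CH3)MgBr (1.3 equiv), THF, −78 °C; then pH 7 buffer
Reagents that add atoms: isopropenylmagnesium bromide, CC(=C)[Mg]Br
Why: Grignard 1,2-addition to the enal at low temperature gives the divinyl carbinol; its new centre is formed unselectively but becomes sp2 in step 5.

**Step 5**
Reactants: 6 (4E,6S)-2,6-dimethylundeca-1,4-dien-9-yn-3-ol
Product: 9 ethyl (4E,6E,8S)-4,8-dimethyltrideca-4,6-dien-11-ynoate, via mixed orthoester 7 (not isolated), via ketene acetal 8 (not isolated)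
Conditions: CH3C(OEt)3 (6 equiv), EtCO2H (5 mol%), xylene, 135 °C, EtOH distilled off
Reagents that add atoms: triethyl orthoacetate, CC(OCC)(OCC)OCC
Why: Johnson–Claisen [3,3]-sigmatropic rearrangement through a chair transition state with the alkenyl substituent equatorial forms the new C–C bond at the unsubstituted isopropenyl terminus, giving the (E)-trisubstituted alkene in conjugation (E,E-diene) and erasing the carbinol centre.

**Step 6**
Reactants: 9 ethyl (4E,6E,8S)-4,8-dimethyltrideca-4,6-dien-11-ynoate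
Product: 10 (4E,6E,8S)-4,8-dimethyltrideca-4,6-dien-11-yn-1-ol
Conditions: LiAlH4 (0.6 equiv), Et2O, 0 °C; then Na2SO4·10H2O
Reagents that add atoms: none
Why: Hydride reduction of the ester to the primary alcohol; the isolated alkyne and the non-conjugated diene are inert to LiAlH4 at 0 °C.

**Step 7**
Reactants: 10 (4E,6E,8S)-4,8-dimethyltrideca-4,6-dien-11-yn-1-ol
Product: 11 (6S,7E,9E)-13-iodo-6,10-dimethyltrideca-7,9-dien-2-yne
Conditions: PPh3, I2, imidazole, CH2Cl2, 0 °C → rt, dark (I2 added to PPh3/imidazole first)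
Reagents that add atoms: iodine, II
Why: Appel-type iodination of the primary alcohol by SN2 on the alkoxyphosphonium ion, with no free iodine left to touch the diene.

**Step 8**
Reactants: 11 (6S,7E,9E)-13-iodo-6,10-dimethyltrideca-7,9-dien-2-yne; 12 3-bromofuran
Product: 14 3-[(4E,6E,8S)-4,8-dimethyltrideca-4,6-dien-11-yn-1-yl]furan, via alkylzinc iodide 13 (not isolated)
Conditions: Zn dust (activated with BrCH2CH2Br/Me3SiCl), LiCl, THF, 40 °C; then 12, Pd(OAc)2 (2 mol%), SPhos (4 mol%), rt → 45 °C
Reagents that add atoms: none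
Why: Knochel zinc insertion into the primary iodide followed by Negishi sp3–sp2 cross-coupling attaches the furan at C3 without β-hydride elimination and tolerates the alkyne and diene.

**Step 9**
Reactants: 14 3-[(4E,6E,8S)-4,8-dimethyltrideca-4,6-dien-11-yn-1-yl]furan
Product: 16 3-[(4E,6E,8S,11E)-12-iodo-4,8-dimethyltrideca-4,6,11-trien-1-yl]furan, via alkenylzirconocene chloride 15 (not isolated)
Conditions: Cp2Zr(H)Cl (2.2 equiv), THF, 50 °C, 1 h, dark; then I2, THF, −20 → 0 °C
Reagents that add atoms: iodine, II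
Why: syn-Hydrozirconation of the alkyne (much faster than addition to the internal diene or the furan), with excess Cp2Zr(H)Cl at 50 °C equilibrating zirconium to the less hindered methyl-bearing carbon (about 10:1 or better, minor regioisomer removed by chromatography), then iodinolysis with retention gives the (E)-2-iodoalkene.

**Step 10**
Reactants: 16 3-[(4E,6E,8S,11E)-12-iodo-4,8-dimethyltrideca-4,6,11-trien-1-yl]furan; 17 methyl (2R)-oxirane-2-carboxylate (methyl (R)-glycidate, 1.5 equiv)
Product: 21 methyl (2R,4E,8S,9E,11E)-15-(furan-3-yl)-4,8,12-trimethyl-2-(propanoyloxy)pentadeca-4,9,11-trienoate, via vinyllithium 18 (not isolated), via vinylmagnesium bromide 19 (not isolated), via bromomagnesium alkoxide 20 (not isolated)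
Conditions: tBuLi (2.05 equiv), Et2O, −78 °C; MgBr2·OEt2, −78 → −40 °C; CuI (15 mol%), 17, THF, −40 → −20 °C; then (EtCO)2O, DMAP (cat.), −20 °C → rt
Reagents that add atoms: propanoic anhydride, CCC(=O)OC(=O)CC
Why: Iodine–lithium exchange and transmetalation keep the alkene geometry, the copper-catalysed SN2 epoxide opening occurs at the unsubstituted CH2 so the bought (R) centre is untouched and becomes C5, and the alkoxide is acylated in the same pot.

**Step 11**
Reactants: 21 methyl (2R,4E,8S,9E,11E)-15-(furan-3-yl)-4,8,12-trimethyl-2-(propanoyloxy)pentadeca-4,9,11-trienoate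
Product: 22 (5R)-5-[(2E,6S,7E,9E)-13-(furan-3-yl)-2,6,10-trimethyltrideca-2,7,9-trien-1-yl]-4-hydroxy-3-methylfuran-2(5H)-one (target)
Conditions: LiN(SiMe3)2 (2.2 equiv), THF, −78 → 0 °C; then 1 M HCl
Reagents that add atoms: none
Why: Dieckmann condensation (intramolecular Claisen): kinetic deprotonation of the propanoate CH2 and 5-exo attack on the methyl ester close the 3-methyltetronic acid, which sits as its unreactive tetronate anion until acidification, so the (R) centre at C5 is not epimerised.

**Compound list**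
1 | (6R)-8-bromo-2,6-dimethyloct-2-ene, (R)-citronellyl bromide | BrCC[C@H](C)CCC=C(C)C | starting material
2 | (6R)-2,6-dimethylundec-2-en-9-yne | CC#CCC[C@H](C)CCC=C(C)C | intermediate
3 | 3,3-dimethyl-5-[(3S)-3-methyloct-6-yn-1-yl]-1,2,4-trioxolane (ozonide) | CC#CCC[C@H](C)CCC1OOC(C)(C)O1 | intermediate
4 | (4S)-4-methylnon-7-ynal | CC#CCC[C@H](C)CCC=O | intermediate
5 | (2E,4S)-4-methylnon-2-en-7-ynal | CC#CCC[C@H](C)/C=C/C=O | intermediate
6 | (4E,6S)-2,6-dimethylundeca-1,4-dien-9-yn-3-ol (both C3 epimers) | CC#CCC[C@H](C)/C=C/C(O)C(C)=C | intermediate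
7 | (4E,6S)-3-(1,1-diethoxyethoxy)-2,6-dimethylundeca-1,4-dien-9-yne (mixed orthoester) | CC#CCC[C@H](C)/C=C/C(OC(C)(OCC)OCC)C(C)=C | intermediate
8 | (4E,6S)-3-[(1-ethoxyethenyl)oxy]-2,6-dimethylundeca-1,4-dien-9-yne (ketene acetal) | CC#CCC[C@H](C)/C=C/C(OC(=C)OCC)C(C)=C | intermediate
9 | ethyl (4E,6E,8S)-4,8-dimethyltrideca-4,6-dien-11-ynoate | CC#CCC[C@H](C)/C=C/C=C(\C)CCC(=O)OCC | intermediate
10 | (4E,6E,8S)-4,8-dimethyltrideca-4,6-dien-11-yn-1-ol | CC#CCC[C@H](C)/C=C/C=C(\C)CCCO | intermediate
11 | (6S,7E,9E)-13-iodo-6,10-dimethyltrideca-7,9-dien-2-yne | CC#CCC[C@H](C)/C=C/C=C(\C)CCCI | intermediate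
12 | 3-bromofuran | Brc1ccoc1 | starting material
13 | [(4E,6E,8S)-4,8-dimethyltrideca-4,6-dien-11-yn-1-yl]zinc iodide | CC#CCC[C@H](C)/C=C/C=C(\C)CCC[Zn]I | intermediate
14 | 3-[(4E,6E,8S)-4,8-dimethyltrideca-4,6-dien-11-yn-1-yl]furan | CC#CCC[C@H](C)/C=C/C=C(\C)CCCc1ccoc1 | intermediate
15 | chlorobis(cyclopentadienyl)[(2E,6S,7E,9E)-13-(furan-3-yl)-6,10-dimethyltrideca-2,7,9-trien-2-yl]zirconium | Cl[Zr](C1C=CC=C1)(C1C=CC=C1)/C(C)=C/CC[C@H](C)/C=C/C=C(\C)CCCc1ccoc1 | intermediate
16 | 3-[(4E,6E,8S,11E)-12-iodo-4,8-dimethyltrideca-4,6,11-trien-1-yl]furan | I/C(C)=C/CC[C@H](C)/C=C/C=C(\C)CCCc1ccoc1 | intermediate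
17 | methyl (2R)-oxirane-2-carboxylate, methyl (R)-glycidate | COC(=O)[C@H]1CO1 | starting material
18 | [(2Z,6S,7E,9E)-13-(furan-3-yl)-6,10-dimethyltrideca-2,7,9-trien-2-yl]lithium | [Li]/C(C)=C/CC[C@H](C)/C=C/C=C(\C)CCCc1ccoc1 | intermediate
19 | [(2E,6S,7E,9E)-13-(furan-3-yl)-6,10-dimethyltrideca-2,7,9-trien-2-yl]magnesium bromide | Br[Mg]/C(C)=C/CC[C@H](C)/C=C/C=C(\C)CCCc1ccoc1 | intermediate
20 | methyl (2R,4E,8S,9E,11E)-2-[(bromomagnesio)oxy]-15-(furan-3-yl)-4,8,12-trimethylpentadeca-4,9,11-trienoate | COC(=O)[C@H](O[Mg]Br)C/C(C)=C/CC[C@H](C)/C=C/C=C(\C)CCCc1ccoc1 | intermediate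
21 | methyl (2R,4E,8S,9E,11E)-15-(furan-3-yl)-4,8,12-trimethyl-2-(propanoyloxy)pentadeca-4,9,11-trienoate | COC(=O)[C@H](OC(=O)CC)C/C(C)=C/CC[C@H](C)/C=C/C=C(\C)CCCc1ccoc1 | intermediate
22 | (5R)-5-[(2E,6S,7E,9E)-13-(furan-3-yl)-2,6,10-trimethyltrideca-2,7,9-trien-1-yl]-4-hydroxy-3-methylfuran-2(5H)-one | CC1=C(O)[C@@H](C/C(C)=C/CC[C@H](C)/C=C/C=C(\C)CCCc2ccoc2)OC1=O | target

**Step count**
Total: 11 steps. Longest linear sequence: 11 steps (1 → 22); 12 and 17 are bought and enter in steps 8 and 10.

**Steps most likely to fail**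

Step 3 (IBX dehydrogenation). The reaction can stall or run on to the dienal, which would destroy the methyl stereocentre. The fallback sets out from 4 and comes back at 5. Aldehyde 4 is selenenylated at the α-carbon with PhSeCl in EtOAc at room temperature to give (4S)-4-methyl-2-(phenylselanyl)non-7-ynal F1. NaIO4 in aqueous THF/MeOH at 0 °C → rt oxidises it to the selenoxide F2, which undergoes syn-elimination at room temperature to give the (E)-enal 5.

Step 5 (Johnson–Claisen). The doubly allylic mixed orthoester can ionise under the acid catalysis, or rearrange through the other allyl unit. The fallback sets out from 6 and comes back at 10, using the acid-free Eschenmoser–Claisen variant. Heating 6 with CH3C(OMe)2NMe2 in xylene at 120–140 °C gives the mixed amide acetal F3. This loses methanol to the ketene N,O-acetal F4, which rearranges [3,3] to (4E,6E,8S)-N,N,4,8-tetramethyltrideca-4,6-dien-11-ynamide F5. LiEt3BH in THF at 0 °C → rt reduces F5 directly to the alcohol 10.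

Step 10 (alkenyl metal, glycidate opening, acylation in one pot). The alkenyl metal may attack the ester carbonyl of 17, halide may open the epoxide, or the in-flask acylation may be incomplete. The fallback sets out from 16 and comes back at 21. Compound 16 is converted as before through 18 into 19. With CuI catalysis in THF/DMPU at −30 → 0 °C, 19 opens potassium (2R)-oxirane-2-carboxylate ([K+].[O-]C(=O)[C@H]1CO1), a carboxylate that offers no electrophilic carbonyl. Acidification gives the hydroxy acid F6. Me3SiCHN2 in PhMe/MeOH gives the hydroxy ester F7, and (EtCO)2O, pyridine and catalytic DMAP give 21.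

**Further compounds**
F1 | step 3 | (4S)-4-methyl-2-(phenylselanyl)non-7-ynal (both C2 epimers) | CC#CCC[C@H](C)CC([Se]c1ccccc1)C=O
F2 | step 3 | (4S)-2-(benzeneseleninyl)-4-methylnon-7-ynal (selenoxide) | CC#CCC[C@H](C)CC([Se](=O)c1ccccc1)C=O
F3 | step 5 | (4E,6S)-3-[1-(dimethylamino)-1-methoxyethoxy]-2,6-dimethylundeca-1,4-dien-9-yne (mixed amide acetal) | CC#CCC[C@H](C)/C=C/C(OC(C)(OC)N(C)C)C(C)=C
F4 | step 5 | (4E,6S)-3-{[1-(dimethylamino)ethenyl]oxy}-2,6-dimethylundeca-1,4-dien-9-yne (ketene N,O-acetal) | CC#CCC[C@H](C)/C=C/C(OC(=C)N(C)C)C(C)=C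
F5 | step 5 | (4E,6E,8S)-N,N,4,8-tetramethyltrideca-4,6-dien-11-ynamide | CC#CCC[C@H](C)/C=C/C=C(\C)CCC(=O)N(C)C
F6 | step 10 | (2R,4E,8S,9E,11E)-15-(furan-3-yl)-2-hydroxy-4,8,12-trimethylpentadeca-4,9,11-trienoic acid | OC(=O)[C@H](O)C/C(C)=C/CC[C@H](C)/C=C/C=C(\C)CCCc1ccoc1
F7 | step 10 | methyl (2R,4E,8S,9E,11E)-15-(furan-3-yl)-2-hydroxy-4,8,12-trimethylpentadeca-4,9,11-trienoate | COC(=O)[C@H](O)C/C(C)=C/CC[C@H](C)/C=C/C=C(\C)CCCc1ccoc1
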